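**Plan**

- Retrosynthetic cuts, in order: the ten benzyl ethers; the chromone ring of the flavonol (its O-1–C-2 bond, its C-2–C-3 bond and the bond from C-4 to ring A, traced back to an aryl bromide); the C-4–C-4a bond of the flavan; the O-1–C-2 aryl ether of the flavan; the Cα=Cβ bond of a chalcone.
- Forward order: chalcone → epoxy ketone → epoxy alcohol → aryl ether diol → flavan pyran ring closed at C-4–C-4a → chromone ring built last on the bromine-bearing carbon → hydrogenolysis.
- Enabling feature: flavan C-4 is benzylic to ring A of the flavonol and para to its O-8, so it can ionise; flavan C-4a is ortho to O-1 and para to O-7, so it is the one nucleophilic carbon within six-membered reach of that cation.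
- Stereochemistry: C-3 and C-2 come from a reagent-controlled Juliá–Colonna epoxidation followed by SN2 opening by a phenoxide (inversion at C-2); C-4 comes from substrate control in the ring closure (all-pseudo-equatorial half-chair), whatever the carbinol configuration.
- The chromone carbonyl is kept out of the ring closure (a bromine stands in for it), because a carbonyl peri to C-4 would capture the cation.

Key step: step 8

Remark: the carbinol carbon of 10 and 11 (future C-4) is planarised in step 8, so either epimer serves; names and SMILES show the anti epimer expected from the reduction.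

**Route**

Step 1
Reactants: 1 2,3-bis(benzyloxy)benzaldehyde
Product: 3 2,3-bis(benzyloxy)phenol, via aryl formate 2 (not isolated)
Conditions: mCPBA, CH2Cl2, rt; then K2CO3 (cat.), MeOH, rt
Reagents that add atoms: 3-chloroperoxybenzoic acid (mCPBA), OOC(=O)c1cccc(Cl)c1
Why: Baeyer–Villiger (Dakin-type) oxidation of the electron-rich aldehyde inserts oxygen on the aryl side to give the formate, whose methanolysis frees the phenol that becomes O-1 of the flavan.

Step 2
Reactants: 4 3,4,5-tris(benzyloxy)benzoic acid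
Product: 5 1-[3,4,5-tris(benzyloxy)phenyl]ethan-1-one
Conditions: MeLi (2.2 equiv), THF, 0 °C to rt; then H2O
Reagents that add atoms: methyllithium, [Li]C
Why: Addition of methyllithium to the lithium carboxylate gives a geminal dialkoxide that collapses to the methyl ketone only on work-up, the classical conversion of an acid into a methyl ketone.

Step 3
Reactants: 5 1-[3,4,5-tris(benzyloxy)phenyl]ethan-1-one
Product: 6 1-[2-bromo-3,4,5-tris(benzyloxy)phenyl]ethan-1-one
Conditions: NBS, MeCN, 0 °C to rt, dark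
Reagents that add atoms: N-bromosuccinimide, O=C1CCC(=O)N1Br
Why: Electrophilic aromatic bromination can only occur at the two equivalent free positions (each ortho to one and para to another benzyloxy group), so the bromine, the placeholder for the later chromone carbonyl carbon, is placed unambiguously next to the acetyl-bearing carbon.

Step 4
Reactants: 6 1-[2-bromo-3,4,5-tris(benzyloxy)phenyl]ethan-1-one; 7 3,4-bis(benzyloxy)benzaldehyde
Product: 8 (E)-1-[2-bromo-3,4,5-tris(benzyloxy)phenyl]-3-[3,4-bis(benzyloxy)phenyl]prop-2-en-1-one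
Conditions: KOH, EtOH–THF, rt
Reagents that add atoms: none
Why: Claisen–Schmidt aldol condensation of the methyl ketone enolate with the non-enolisable aldehyde gives the (E)-enone under thermodynamic control.

Step 5
Reactants: 8 (E)-1-[2-bromo-3,4,5-tris(benzyloxy)phenyl]-3-[3,4-bis(benzyloxy)phenyl]prop-2-en-1-one
Product: 9 [2-bromo-3,4,5-tris(benzyloxy)phenyl]{(2R,3S)-3-[3,4-bis(benzyloxy)phenyl]oxiran-2-yl}methanone
Conditions: poly-L-leucine, urea–H2O2, DBU, THF, rt
Reagents that add atoms: urea–hydrogen peroxide, NC(N)=O.OO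
Why: Juliá–Colonna epoxidation (conjugate addition of hydroperoxide and ring closure on the helical polypeptide) is reagent-controlled and, by analogy with chalcone itself for which the L-polymer gives the (2R,3S)-oxide, should set both oxirane carbons, the future C-3 and (before inversion) C-2.

Step 6
Reactants: 9 [2-bromo-3,4,5-tris(benzyloxy)phenyl]{(2R,3S)-3-[3,4-bis(benzyloxy)phenyl]oxiran-2-yl}methanone
Product: 10 (S)-[2-bromo-3,4,5-tris(benzyloxy)phenyl]{(2S,3S)-3-[3,4-bis(benzyloxy)phenyl]oxiran-2-yl}methanol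
Conditions: NaBH4, MeOH–THF, −20 °C
Reagents that add atoms: none
Why: Hydride reduction of the α,β-epoxy ketone under mildly basic conditions leaves the acid-sensitive aryl oxirane untouched and should favour the anti carbinol, whose configuration is immaterial because this carbon is ionised in step 8.

Step 7
Reactants: 10 (S)-[2-bromo-3,4,5-tris(benzyloxy)phenyl]{(2S,3S)-3-[3,4-bis(benzyloxy)phenyl]oxiran-2-yl}methanol; 3 2,3-bis(benzyloxy)phenol
Product: 11 (1S,2S,3R)-1-[2-bromo-3,4,5-tris(benzyloxy)phenyl]-3-[3,4-bis(benzyloxy)phenyl]-3-[2,3-bis(benzyloxy)phenoxy]propane-1,2-diol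
Conditions: Cs2CO3 (0.5 equiv), DMF, 70 °C
Reagents that add atoms: none
Why: SN2 opening of the aryl oxirane by the caesium phenoxide at the benzylic carbon remote from the carbinol (the known opening of 3-arylglycidols by phenoxides) forms the O-1–C-2 ether with inversion to give 2R and leaves C-3 untouched, while phenoxide as the only base keeps alkoxide formation and hence Payne migration down.

Step 8
Reactants: 11 (1S,2S,3R)-1-[2-bromo-3,4,5-tris(benzyloxy)phenyl]-3-[3,4-bis(benzyloxy)phenyl]-3-[2,3-bis(benzyloxy)phenoxy]propane-1,2-diol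
Product: 12 (2R,3S,4S)-7,8-bis(benzyloxy)-2-[3,4-bis(benzyloxy)phenyl]-4-[2-bromo-3,4,5-tris(benzyloxy)phenyl]chroman-3-ol
Conditions: Sc(OTf)3 (10 mol %), CH2Cl2–(CF3)2CHOH 4:1, −20 °C to rt
Reagents that add atoms: none
Why: Sc(OTf)3 in the ionising solvent converts the benzylic hydroxyl at the future C-4 into a benzylic cation stabilised by the para benzyloxy group of the bromo-tris(benzyloxy)phenyl ring, and this cation is captured by C-4a of the 2,3-bis(benzyloxy)phenoxy ring (the only free position ortho to the ether oxygen, also para to a benzyloxy group) with loss of a proton, an intramolecular Friedel–Crafts alkylation. The closest known reaction types are the acid-mediated cyclisations of 1-aryl-3-aryloxypropanols and of 3-arylglycidyl aryl ethers to 4-arylchromans and trans-4-arylchroman-3-ols, and the C-4 arylation of flavan-3,4-diols. The pyran ring closes in the six-membered aryl-participation mode (Ar2-6, ortho carbon of the aryl ether attacking an exocyclic cationic carbon). The new stereocentre C-4 is set by the existing C-2 and C-3 centres, because in the half-chair transition state the aryl group at C-2, the hydroxyl at C-3 and the aryl group at C-4 are all pseudo-equatorial, so the 3,4-trans isomer should form from either carbinol epimer of 11. The step needs ionisation at the C-4 hydroxyl and not at the benzylic C-2 aryl ether, and ring closure faster than 1,2-hydride shift or indane formation through the C-2 aryl ring, which the more basic hydroxyl, the low temperature, the six-membered ring size and the doubly activated (ortho-O and para-O) nucleophilic carbon should secure. No carbonyl is present peri to C-4 at this stage, so the cation cannot be diverted to a cyclic oxocarbenium ion.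

Step 9
Reactants: 12 (2R,3S,4S)-7,8-bis(benzyloxy)-2-[3,4-bis(benzyloxy)phenyl]-4-[2-bromo-3,4,5-tris(benzyloxy)phenyl]chroman-3-ol
Product: 13 (2R,3S,4S)-3,7,8-tris(benzyloxy)-2-[3,4-bis(benzyloxy)phenyl]-4-[2-bromo-3,4,5-tris(benzyloxy)phenyl]chromane
Conditions: NaH, BnBr, n-Bu4NI (cat.), THF–DMF, 0 °C to rt
Reagents that add atoms: benzyl bromide, BrCc1ccccc1
Why: Williamson etherification masks the only free hydroxyl as a benzyl ether so that it survives the organolithium and acylation steps and is removed with the other benzyl groups at the end.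

Step 10
Reactants: 13 (2R,3S,4S)-3,7,8-tris(benzyloxy)-2-[3,4-bis(benzyloxy)phenyl]-4-[2-bromo-3,4,5-tris(benzyloxy)phenyl]chromane; 14 2-(benzyloxy)-N-methoxy-N-methylacetamide
Product: 16 2-(benzyloxy)-1-{2,3,4-tris(benzyloxy)-6-[(2R,3S,4R)-3,7,8-tris(benzyloxy)-2-[3,4-bis(benzyloxy)phenyl]chroman-4-yl]phenyl}ethan-1-one, via aryllithium 15 (not isolated)
Conditions: t-BuLi (2.1 equiv), THF, −78 °C; then 14, −78 to 0 °C; H2O
Reagents that add atoms: none
Why: Bromine–lithium exchange at −78 °C is faster than any deprotonation, and the aryllithium is acylated once by the N-methoxy-N-methylamide through its stable chelated tetrahedral adduct, which plants the future C-4 and C-3 carbons of the chromone on the carbon next to the flavan-bearing one.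

Step 11
Reactants: 16 2-(benzyloxy)-1-{2,3,4-tris(benzyloxy)-6-[(2R,3S,4R)-3,7,8-tris(benzyloxy)-2-[3,4-bis(benzyloxy)phenyl]chroman-4-yl]phenyl}ethan-1-one
Product: 17 2-(benzyloxy)-1-{3,4-bis(benzyloxy)-2-hydroxy-6-[(2R,3S,4R)-3,7,8-tris(benzyloxy)-2-[3,4-bis(benzyloxy)phenyl]chroman-4-yl]phenyl}ethan-1-one
Conditions: MgBr2·OEt2, toluene–Et2O, 60 °C; aqueous work-up
Reagents that add atoms: none
Why: Magnesium chelation between the ketone oxygen and the one aryl benzyloxy group ortho to it activates only that ether for attack by bromide (chelation-controlled selective debenzylation), which unveils the phenol that becomes O-1 of the flavonol.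

Step 12
Reactants: 17 2-(benzyloxy)-1-{3,4-bis(benzyloxy)-2-hydroxy-6-[(2R,3S,4R)-3,7,8-tris(benzyloxy)-2-[3,4-bis(benzyloxy)phenyl]chroman-4-yl]phenyl}ethan-1-one; 18 3,4-bis(benzyloxy)benzoyl chloride
Product: 20 3,7,8-tris(benzyloxy)-2-[3,4-bis(benzyloxy)phenyl]-5-[(2R,3S,4R)-3,7,8-tris(benzyloxy)-2-[3,4-bis(benzyloxy)phenyl]chroman-4-yl]-4H-chromen-4-one, via 1,3-diketone 19 (not isolated)
Conditions: LiN(SiMe3)2 (3.2 equiv), THF, −78 °C; 18, −78 °C to rt; aqueous work-up; then TsOH·H2O (cat.), toluene, 60 °C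
Reagents that add atoms: none
Why: The lithium phenoxide–enolate dianion is acylated on carbon by the aroyl chloride (the direct variant of the Baker–Venkataraman route) and the resulting 2-hydroxyaryl 1,3-diketone cyclodehydrates under mild acid to the 3-benzyloxyflavone.

Step 13
Reactants: 20 3,7,8-tris(benzyloxy)-2-[3,4-bis(benzyloxy)phenyl]-5-[(2R,3S,4R)-3,7,8-tris(benzyloxy)-2-[3,4-bis(benzyloxy)phenyl]chroman-4-yl]-4H-chromen-4-one
Product: 21 2-(3,4-dihydroxyphenyl)-5-[(2R,3S,4R)-2-(3,4-dihydroxyphenyl)-3,7,8-trihydroxychroman-4-yl]-3,7,8-trihydroxy-4H-chromen-4-one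
Conditions: H2 (1 atm), Pd(OH)2/C, THF–MeOH, rt, argon-flushed work-up
Reagents that add atoms: none
Why: Hydrogenolysis over Pd(OH)2/C should cleave all ten benzyl ethers without touching the flavonol or the benzylic C-2–O-1 bond of the flavan, as in the debenzylation of protected catechins and procyanidins, and leaves the three stereocentres intact.

**Compound list**

1 | 2,3-bis(benzyloxy)benzaldehyde | O=Cc1cccc(OCc2ccccc2)c1OCc1ccccc1 | starting material
2 | 2,3-bis(benzyloxy)phenyl formate | O=COc1cccc(OCc2ccccc2)c1OCc1ccccc1 | intermediate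
3 | 2,3-bis(benzyloxy)phenol | Oc1cccc(OCc2ccccc2)c1OCc1ccccc1 | intermediate
4 | 3,4,5-tris(benzyloxy)benzoic acid | OC(=O)c1cc(OCc2ccccc2)c(OCc2ccccc2)c(OCc2ccccc2)c1 | starting material
5 | 1-[3,4,5-tris(benzyloxy)phenyl]ethan-1-one | CC(=O)c1cc(OCc2ccccc2)c(OCc2ccccc2)c(OCc2ccccc2)c1 | intermediate
6 | 1-[2-bromo-3,4,5-tris(benzyloxy)phenyl]ethan-1-one | CC(=O)c1cc(OCc2ccccc2)c(OCc2ccccc2)c(OCc2ccccc2)c1Br | intermediate
7 | 3,4-bis(benzyloxy)benzaldehyde | O=Cc1ccc(OCc2ccccc2)c(OCc2ccccc2)c1 | starting material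
8 | (E)-1-[2-bromo-3,4,5-tris(benzyloxy)phenyl]-3-[3,4-bis(benzyloxy)phenyl]prop-2-en-1-one | O=C(/C=C/c1ccc(OCc2ccccc2)c(OCc2ccccc2)c1)c1cc(OCc2ccccc2)c(OCc2ccccc2)c(OCc2ccccc2)c1Br | intermediate
9 | [2-bromo-3,4,5-tris(benzyloxy)phenyl]{(2R,3S)-3-[3,4-bis(benzyloxy)phenyl]oxiran-2-yl}methanone | O=C(c1cc(OCc2ccccc2)c(OCc2ccccc2)c(OCc2ccccc2)c1Br)[C@@H]1O[C@H]1c1ccc(OCc2ccccc2)c(OCc2ccccc2)c1 | intermediate
10 | (S)-[2-bromo-3,4,5-tris(benzyloxy)phenyl]{(2S,3S)-3-[3,4-bis(benzyloxy)phenyl]oxiran-2-yl}methanol (anti epimer) | O[C@@H](c1cc(OCc2ccccc2)c(OCc2ccccc2)c(OCc2ccccc2)c1Br)[C@@H]1O[C@H]1c1ccc(OCc2ccccc2)c(OCc2ccccc2)c1 | intermediate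
11 | (1S,2S,3R)-1-[2-bromo-3,4,5-tris(benzyloxy)phenyl]-3-[3,4-bis(benzyloxy)phenyl]-3-[2,3-bis(benzyloxy)phenoxy]propane-1,2-diol | O[C@@H](c1cc(OCc2ccccc2)c(OCc2ccccc2)c(OCc2ccccc2)c1Br)[C@H](O)[C@@H](c1ccc(OCc2ccccc2)c(OCc2ccccc2)c1)Oc1cccc(OCc2ccccc2)c1OCc1ccccc1 | intermediate
12 | (2R,3S,4S)-7,8-bis(benzyloxy)-2-[3,4-bis(benzyloxy)phenyl]-4-[2-bromo-3,4,5-tris(benzyloxy)phenyl]chroman-3-ol; 2,3-trans-3,4-trans, same spatial arrangement at C-4 as 4R in the target (the descriptor changes because bromine raises the priority of the aryl group) | Brc1c(OCc2ccccc2)c(OCc2ccccc2)c(OCc2ccccc2)cc1[C@@H]1c2ccc(OCc3ccccc3)c(OCc3ccccc3)c2O[C@H](c2ccc(OCc3ccccc3)c(OCc3ccccc3)c2)[C@H]1O | intermediate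
13 | (2R,3S,4S)-3,7,8-tris(benzyloxy)-2-[3,4-bis(benzyloxy)phenyl]-4-[2-bromo-3,4,5-tris(benzyloxy)phenyl]chromane | Brc1c(OCc2ccccc2)c(OCc2ccccc2)c(OCc2ccccc2)cc1[C@@H]1c2ccc(OCc3ccccc3)c(OCc3ccccc3)c2O[C@H](c2ccc(OCc3ccccc3)c(OCc3ccccc3)c2)[C@H]1OCc1ccccc1 | intermediate
14 | 2-(benzyloxy)-N-methoxy-N-methylacetamide | CON(C)C(=O)COCc1ccccc1 | starting material
15 | {2,3,4-tris(benzyloxy)-6-[(2R,3S,4R)-3,7,8-tris(benzyloxy)-2-[3,4-bis(benzyloxy)phenyl]chroman-4-yl]phenyl}lithium | [Li]c1c(OCc2ccccc2)c(OCc2ccccc2)c(OCc2ccccc2)cc1[C@@H]1c2ccc(OCc3ccccc3)c(OCc3ccccc3)c2O[C@H](c2ccc(OCc3ccccc3)c(OCc3ccccc3)c2)[C@H]1OCc1ccccc1 | intermediate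
16 | 2-(benzyloxy)-1-{2,3,4-tris(benzyloxy)-6-[(2R,3S,4R)-3,7,8-tris(benzyloxy)-2-[3,4-bis(benzyloxy)phenyl]chroman-4-yl]phenyl}ethan-1-one | O=C(COCc1ccccc1)c1c(OCc2ccccc2)c(OCc2ccccc2)c(OCc2ccccc2)cc1[C@@H]1c2ccc(OCc3ccccc3)c(OCc3ccccc3)c2O[C@H](c2ccc(OCc3ccccc3)c(OCc3ccccc3)c2)[C@H]1OCc1ccccc1 | intermediate
17 | 2-(benzyloxy)-1-{3,4-bis(benzyloxy)-2-hydroxy-6-[(2R,3S,4R)-3,7,8-tris(benzyloxy)-2-[3,4-bis(benzyloxy)phenyl]chroman-4-yl]phenyl}ethan-1-one | O=C(COCc1ccccc1)c1c(O)c(OCc2ccccc2)c(OCc2ccccc2)cc1[C@@H]1c2ccc(OCc3ccccc3)c(OCc3ccccc3)c2O[C@H](c2ccc(OCc3ccccc3)c(OCc3ccccc3)c2)[C@H]1OCc1ccccc1 | intermediate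
18 | 3,4-bis(benzyloxy)benzoyl chloride | O=C(Cl)c1ccc(OCc2ccccc2)c(OCc2ccccc2)c1 | starting material
19 | 2-(benzyloxy)-1-[3,4-bis(benzyloxy)phenyl]-3-{3,4-bis(benzyloxy)-2-hydroxy-6-[(2R,3S,4R)-3,7,8-tris(benzyloxy)-2-[3,4-bis(benzyloxy)phenyl]chroman-4-yl]phenyl}propane-1,3-dione (epimers at the central carbon, in equilibrium with enol forms) | O=C(c1ccc(OCc2ccccc2)c(OCc2ccccc2)c1)C(OCc1ccccc1)C(=O)c1c(O)c(OCc2ccccc2)c(OCc2ccccc2)cc1[C@@H]1c2ccc(OCc3ccccc3)c(OCc3ccccc3)c2O[C@H](c2ccc(OCc3ccccc3)c(OCc3ccccc3)c2)[C@H]1OCc1ccccc1 | intermediate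
20 | 3,7,8-tris(benzyloxy)-2-[3,4-bis(benzyloxy)phenyl]-5-[(2R,3S,4R)-3,7,8-tris(benzyloxy)-2-[3,4-bis(benzyloxy)phenyl]chroman-4-yl]-4H-chromen-4-one | O=c1c(OCc2ccccc2)c(-c2ccc(OCc3ccccc3)c(OCc3ccccc3)c2)oc2c(OCc3ccccc3)c(OCc3ccccc3)cc([C@@H]3c4ccc(OCc5ccccc5)c(OCc5ccccc5)c4O[C@H](c4ccc(OCc5ccccc5)c(OCc5ccccc5)c4)[C@H]3OCc3ccccc3)c12 | intermediate
21 | 2-(3,4-dihydroxyphenyl)-5-[(2R,3S,4R)-2-(3,4-dihydroxyphenyl)-3,7,8-trihydroxychroman-4-yl]-3,7,8-trihydroxy-4H-chromen-4-one | O=c1c(O)c(-c2ccc(O)c(O)c2)oc2c(O)c(O)cc([C@@H]3c4ccc(O)c(O)c4O[C@H](c4ccc(O)c(O)c4)[C@H]3O)c12 | target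

**Step count and risks**

Total step count: 13. Longest linear sequence: 12 steps (steps 2 to 13, from 4 to 21).

Steps most likely to fail:

Step 8 (key ring closure). The cation may be captured with poor facial selectivity at C-4, may undergo 1,2-hydride shift from C-3 to a ketone, or ionisation may occur at the benzylic C-2 aryl ether with loss of the phenol. The fallback replaces the free cation by a neighbouring-group-controlled displacement. It sets out from 11, which is acetylated on both hydroxyls (Ac2O, pyridine, DMAP) to the 1,2-di-O-acetyl derivative of 11 F1. Me3SiOTf (CH2Cl2, −40 °C) ionises the benzylic acetate, the acetoxy group on the neighbouring carbon closes onto it to the trans-1,3-dioxolan-2-ylium ion, and the arene opens this ion at C-4 with inversion. This should give the 3,4-trans 3-O-acetyl derivative of 12 F2, with the hydride shift blocked. Methanolysis (K2CO3, MeOH) brings the sequence back to the route at 12.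

Step 7 (phenoxide opening). The oxirane may migrate to the neighbouring carbinol (Payne rearrangement) before it is opened, so that the phenoxide enters at the wrong benzylic carbon, or the phenoxide may attack C-3. The fallback removes the free hydroxyl. It sets out from 10, which is converted (MeOCH2Cl, i-Pr2NEt, CH2Cl2) into the O-methoxymethyl ether of 10 F3. Opening with 3 and Cs2CO3 as in step 7 gives the 1-O-methoxymethyl ether of 11 F4. Under the conditions of step 8 the benzylic acetal oxygen is ionised in place of the hydroxyl, so the sequence comes back to the route at 12.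

Step 12 (chromone annulation). The hindered enolate or the phenoxide may be acylated on oxygen instead of carbon, and the crowded diketone may cyclise sluggishly. The fallback uses intramolecular acyl transfer. It sets out from 17, whose phenol is esterified with 18 (Et3N, DMAP, CH2Cl2) to the 3,4-bis(benzyloxy)benzoate ester of 17 F5. Baker–Venkataraman rearrangement (KOt-Bu, THF, 0 °C) moves the aroyl group from oxygen to the α-carbon through a six-membered transition state, and the sequence comes back to the route at 19, which is cyclised by the acid treatment of step 12 to 20.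

Further compounds
F1 | step 8 | (1S,2R,3R)-1-[2-bromo-3,4,5-tris(benzyloxy)phenyl]-3-[3,4-bis(benzyloxy)phenyl]-3-[2,3-bis(benzyloxy)phenoxy]propane-1,2-diyl diacetate | CC(=O)O[C@@H](c1cc(OCc2ccccc2)c(OCc2ccccc2)c(OCc2ccccc2)c1Br)[C@H](OC(C)=O)[C@@H](c1ccc(OCc2ccccc2)c(OCc2ccccc2)c1)Oc1cccc(OCc2ccccc2)c1OCc1ccccc1
F2 | step 8 | (2R,3S,4S)-7,8-bis(benzyloxy)-2-[3,4-bis(benzyloxy)phenyl]-4-[2-bromo-3,4,5-tris(benzyloxy)phenyl]chroman-3-yl acetate | Brc1c(OCc2ccccc2)c(OCc2ccccc2)c(OCc2ccccc2)cc1[C@@H]1c2ccc(OCc3ccccc3)c(OCc3ccccc3)c2O[C@H](c2ccc(OCc3ccccc3)c(OCc3ccccc3)c2)[C@H]1OC(C)=O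
F3 | step 7 | (2R,3S)-2-{(S)-[2-bromo-3,4,5-tris(benzyloxy)phenyl](methoxymethoxy)methyl}-3-[3,4-bis(benzyloxy)phenyl]oxirane | COCO[C@@H](c1cc(OCc2ccccc2)c(OCc2ccccc2)c(OCc2ccccc2)c1Br)[C@@H]1O[C@H]1c1ccc(OCc2ccccc2)c(OCc2ccccc2)c1
F4 | step 7 | (1R,2R,3S)-3-[2-bromo-3,4,5-tris(benzyloxy)phenyl]-1-[3,4-bis(benzyloxy)phenyl]-1-[2,3-bis(benzyloxy)phenoxy]-3-(methoxymethoxy)propan-2-ol | COCO[C@@H](c1cc(OCc2ccccc2)c(OCc2ccccc2)c(OCc2ccccc2)c1Br)[C@H](O)[C@@H](c1ccc(OCc2ccccc2)c(OCc2ccccc2)c1)Oc1cccc(OCc2ccccc2)c1OCc1ccccc1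
F5 | step 12 | 2-[2-(benzyloxy)acetyl]-5,6-bis(benzyloxy)-3-[(2R,3S,4R)-3,7,8-tris(benzyloxy)-2-[3,4-bis(benzyloxy)phenyl]chroman-4-yl]phenyl 3,4-bis(benzyloxy)benzoate | O=C(COCc1ccccc1)c1c(OC(=O)c2ccc(OCc3ccccc3)c(OCc3ccccc3)c2)c(OCc2ccccc2)c(OCc2ccccc2)cc1[C@@H]1c2ccc(OCc3ccccc3)c(OCc3ccccc3)c2O[C@H](c2ccc(OCc3ccccc3)c(OCc3ccccc3)c2)[C@H]1OCc1ccccc1
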